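**Retrosynthetic overview**

- The acid comes from its methyl ester, and the (E)-2-methyl-2-enoate end is built last by cross-metathesis of a terminal alkene with methyl methacrylate.
- Key disconnection: the furan–CH2 | CH2–allyl bond. Furan-3-carbaldehyde, as its N–H hydrazone (a 3-furylmethyl carbanion surrogate), is joined under Pd(0) to an allylic tert-butyl carbonate. Two normally electrophilic carbons are joined, with loss of N2 and CO2.
- The allyl carbonate partner comes from an epoxy triflate and an allyl Grignard reagent. The epoxy alcohol comes from Sharpless epoxidation of the (E)-12-hydroxy farnesyl carbonate, made by SeO2 oxidation of the carbonate of (2E,6E)-farnesol. The carbonate is first the protecting group, then the leaving group.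
- Rings: the furan is bought intact and attached late. The only ring formed is the oxirane (Sharpless step), which sets both stereocentres before the furan arrives.

Assumption: (2E,6E)-farnesol of high isomeric purity is used; the enantiomeric purity of the product is that of the Sharpless step (about 90–95% ee expected).

**Step 1**
Reactants: 1 (2E,6E)-farnesol
Product: 2 tert-butyl (2E,6E)-3,7,11-trimethyldodeca-2,6,10-trien-1-yl carbonate
Conditions: Boc2O (1.5 equiv), DMAP (10 mol%), MeCN, rt
Reagents that add atoms: di-tert-butyl dicarbonate, CC(C)(C)OC(=O)OC(=O)OC(C)(C)C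
Why: DMAP-catalysed O-acylation of the primary allylic alcohol gives the tert-butyl carbonate, which protects C-1 through steps 2–4 and later serves as the leaving group of the key step.

**Step 2**
Reactants: 2 tert-butyl (2E,6E)-3,7,11-trimethyldodeca-2,6,10-trien-1-yl carbonate
Product: 3 tert-butyl (2E,6E,10E)-12-hydroxy-3,7,11-trimethyldodeca-2,6,10-trien-1-yl carbonate
Conditions: SeO2 (10 mol%), t-BuOOH (3 equiv), salicylic acid (10 mol%), CH2Cl2, rt
Reagents that add atoms: tert-butyl hydroperoxide, CC(C)(C)OO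
Why: Catalytic SeO2/t-BuOOH allylic oxidation (Riley oxidation, ene reaction then [2,3]-sigmatropic shift) attacks the (E)-methyl of the terminal trisubstituted alkene, the 2,3-alkene being deactivated by the allylic carbonate, and gives the (E)-allylic alcohol needed for a trans epoxide.

**Step 3**
Reactants: 3 tert-butyl (2E,6E,10E)-12-hydroxy-3,7,11-trimethyldodeca-2,6,10-trien-1-yl carbonate
Product: 4 tert-butyl (2E,6E)-9-[(2S,3S)-3-(hydroxymethyl)-3-methyloxiran-2-yl]-3,7-dimethylnona-2,6-dien-1-yl carbonate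
Conditions: Ti(Oi-Pr)4 (10 mol%), L-(+)-diethyl tartrate (12 mol%), t-BuOOH (2 equiv, anhydrous), 4 Å MS, CH2Cl2, −20 °C
Reagents that add atoms: tert-butyl hydroperoxide, CC(C)(C)OO
Why: Catalytic Sharpless asymmetric epoxidation touches only the allylic-alcohol alkene and, with L-(+)-tartrate, delivers oxygen to the face of the (E)-2-methylalk-2-en-1-ol that gives the (2S,3S)-epoxy alcohol, so both stereocentres of the target are set here and the E geometry fixes their trans relationship.

**Step 4**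
Reactants: 4 tert-butyl (2E,6E)-9-[(2S,3S)-3-(hydroxymethyl)-3-methyloxiran-2-yl]-3,7-dimethylnona-2,6-dien-1-yl carbonate; 5 allylmagnesium bromide
Product: 7 tert-butyl (2E,6E)-9-[(2S,3S)-3-(but-3-en-1-yl)-3-methyloxiran-2-yl]-3,7-dimethylnona-2,6-dien-1-yl carbonate, via epoxy triflate 6 (not isolated)
Conditions: Tf2O, 2,6-lutidine, CH2Cl2, −78 °C; then 5 (1.2 equiv), CuBr·SMe2 (10 mol%), Et2O–THF, −78 °C
Reagents that add atoms: none
Why: The primary epoxy triflate formed at −78 °C is displaced in an SN2 Cu(I)-catalysed Grignard coupling far faster than the reagent attacks the hindered epoxide or the tert-butyl carbonate, so the new C–C bond forms one carbon away from the stereocentres, which are not touched.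

**Step 5 (key step)**
Reactants: 7 tert-butyl (2E,6E)-9-[(2S,3S)-3-(but-3-en-1-yl)-3-methyloxiran-2-yl]-3,7-dimethylnona-2,6-dien-1-yl carbonate; 8 furan-3-carbaldehyde
Product: 10 3-[(3E,7E)-10-[(2S,3S)-3-(but-3-en-1-yl)-3-methyloxiran-2-yl]-4,8-dimethyldeca-3,7-dien-1-yl]furan, via furan-3-carbaldehyde hydrazone 9 (not isolated)
Conditions: 8 (1.5 equiv), N2H4·H2O (1.6 equiv), THF, rt, evaporate; then 7, Pd2(dba)3 (2.5 mol%), dppf (6 mol%), THF, 40 °C
Reagents that add atoms: none
Why: Proposed new method: Pd(0) ionises the allylic tert-butyl carbonate with loss of CO2 to a (π-allyl)Pd tert-butoxide pair, tert-butoxide deprotonates N–H hydrazone 9 to a diaza-allyl anion whose carbon terminus (the former aldehyde carbon, now nucleophilic) attacks the unsubstituted allyl terminus, and the resulting monoalkyl diazene loses N2 (Wolff–Kishner type) to leave the CH2–CH2 link with the E alkene retained and no stereocentre touched; the closest known reaction type is the Pd-catalysed Tsuji–Trost allylation with N-unsubstituted aldehyde hydrazones as alkyl-carbanion surrogates (carbonyl umpolung), combined here with decarboxylative allyl-carbonate activation and extended to a trisubstituted terpenoid allyl carbonate.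

**Step 6**
Reactants: 10 3-[(3E,7E)-10-[(2S,3S)-3-(but-3-en-1-yl)-3-methyloxiran-2-yl]-4,8-dimethyldeca-3,7-dien-1-yl]furan; 11 methyl methacrylate
Product: 12 methyl (2E)-5-[(2S,3S)-3-[(3E,7E)-10-(furan-3-yl)-3,7-dimethyldeca-3,7-dien-1-yl]-2-methyloxiran-2-yl]-2-methylpent-2-enoate
Conditions: 11 (10 equiv), Grubbs II (5 mol%), CH2Cl2, 40 °C
Reagents that add atoms: none
Why: Ru-catalysed olefin cross-metathesis of the terminal alkene with the 1,1-disubstituted methacrylate gives the trisubstituted enoate with E geometry, while the trisubstituted alkenes, furan and epoxide are spectators.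

**Step 7**
Reactants: 12 methyl (2E)-5-[(2S,3S)-3-[(3E,7E)-10-(furan-3-yl)-3,7-dimethyldeca-3,7-dien-1-yl]-2-methyloxiran-2-yl]-2-methylpent-2-enoate
Product: 13 (2E)-5-[(2S,3S)-3-[(3E,7E)-10-(furan-3-yl)-3,7-dimethyldeca-3,7-dien-1-yl]-2-methyloxiran-2-yl]-2-methylpent-2-enoic acid
Conditions: LiOH·H2O (5 equiv), THF–MeOH–H2O (3:1:1), rt; then 0.5 M HCl to pH 5, 0 °C
Reagents that add atoms: lithium hydroxide, [Li+].[OH-]
Why: Saponification of the methyl ester (BAc2) under conditions that the epoxide and furan tolerate, with acidification only to pH 5 in the cold to avoid epoxide opening; no stereocentre is affected.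

**Compound list**

1 | (2E,6E)-farnesol | OC/C=C(\C)CC/C=C(\C)CCC=C(C)C | starting material
2 | tert-butyl (2E,6E)-3,7,11-trimethyldodeca-2,6,10-trien-1-yl carbonate | CC(C)(C)OC(=O)OC/C=C(\C)CC/C=C(\C)CCC=C(C)C | intermediate
3 | tert-butyl (2E,6E,10E)-12-hydroxy-3,7,11-trimethyldodeca-2,6,10-trien-1-yl carbonate | CC(C)(C)OC(=O)OC/C=C(\C)CC/C=C(\C)CC/C=C(\C)CO | intermediate
4 | tert-butyl (2E,6E)-9-[(2S,3S)-3-(hydroxymethyl)-3-methyloxiran-2-yl]-3,7-dimethylnona-2,6-dien-1-yl carbonate | CC(C)(C)OC(=O)OC/C=C(\C)CC/C=C(\C)CC[C@@H]1O[C@@]1(C)CO | intermediate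
5 | allylmagnesium bromide | C=CC[Mg]Br | starting material
6 | epoxy triflate: [(2S,3S)-3-[(3E,7E)-9-[(tert-butoxycarbonyl)oxy]-3,7-dimethylnona-3,7-dien-1-yl]-2-methyloxiran-2-yl]methyl trifluoromethanesulfonate | CC(C)(C)OC(=O)OC/C=C(\C)CC/C=C(\C)CC[C@@H]1O[C@@]1(C)COS(=O)(=O)C(F)(F)F | intermediate
7 | tert-butyl (2E,6E)-9-[(2S,3S)-3-(but-3-en-1-yl)-3-methyloxiran-2-yl]-3,7-dimethylnona-2,6-dien-1-yl carbonate | CC(C)(C)OC(=O)OC/C=C(\C)CC/C=C(\C)CC[C@@H]1O[C@@]1(C)CCC=C | intermediate
8 | furan-3-carbaldehyde | O=Cc1ccoc1 | starting material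
9 | furan-3-carbaldehyde hydrazone, (E)-(furan-3-ylmethylidene)hydrazine | N/N=C/c1ccoc1 | intermediate
10 | 3-[(3E,7E)-10-[(2S,3S)-3-(but-3-en-1-yl)-3-methyloxiran-2-yl]-4,8-dimethyldeca-3,7-dien-1-yl]furan | C/C(=C\CCc1ccoc1)CC/C=C(\C)CC[C@@H]1O[C@@]1(C)CCC=C | intermediate
11 | methyl methacrylate | C=C(C)C(=O)OC | starting material
12 | methyl (2E)-5-[(2S,3S)-3-[(3E,7E)-10-(furan-3-yl)-3,7-dimethyldeca-3,7-dien-1-yl]-2-methyloxiran-2-yl]-2-methylpent-2-enoate | C/C(=C\CCc1ccoc1)CC/C=C(\C)CC[C@@H]1O[C@@]1(C)CC/C=C(\C)C(=O)OC | intermediate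
13 | (2E)-5-[(2S,3S)-3-[(3E,7E)-10-(furan-3-yl)-3,7-dimethyldeca-3,7-dien-1-yl]-2-methyloxiran-2-yl]-2-methylpent-2-enoic acid | C/C(=C\CCc1ccoc1)CC/C=C(\C)CC[C@@H]1O[C@@]1(C)CC/C=C(\C)C(=O)O | target

**Step count and risks**

Total step count: 7. Longest linear sequence: 7 (linear from farnesol; the furan aldehyde, allyl Grignard reagent and methacrylate are bought).

Most likely to fail, first: step 5. The hydrazone may be allylated on nitrogen, the π-allyl may be trapped by tert-butoxide or lose a proton to a triene, and branched attack or partial E/Z loss at the 3,4-alkene is possible. The fallback keeps a reversed-polarity furylmethyl donor but uses a sulfonyl carbanion and an SN2 step. It sets out from 7. NaOMe in MeOH removes the carbonate to give the free allylic alcohol F1. CBr4/PPh3 (CH2Cl2, 0 °C) converts it into the allylic bromide F2. 3-[(Phenylsulfonyl)methyl]furan F3, made from 3-(bromomethyl)furan and sodium benzenesulfinate in DMF, is lithiated (n-BuLi, THF, −78 °C) and alkylated with F2 to give the alkylated sulfone F4. Na(Hg), Na2HPO4, MeOH–THF at −20 °C then removes the sulfonyl group; the sulfonyl-bearing carbon is furylic and not allylic, so no alkene migration is expected. This comes back to the route at 10.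

Second: step 4. The epoxy triflate may decompose, or the allyl reagent may attack the carbonate or open the epoxide. The fallback replaces the allyl-copper coupling and the later cross-metathesis by a two-carbon aza-enolate alkylation and a Wittig olefination. It sets out from 4 and uses the same triflate 6. Lithiated acetaldehyde N-cyclohexylimine (LDA, THF, −78 °C) is alkylated by 6 to give the imine F5. Buffered hydrolysis (AcOH–NaOAc, pH 4.5, 0 °C) gives the epoxy aldehyde F6. Methyl 2-(triphenylphosphoranylidene)propanoate (CH2Cl2, rt) gives the (E)-enoate carbonate F7. F7 is then coupled with hydrazone 9 under the conditions of step 5 and comes back to the route at 12.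

Third: step 2. The yield is expected to be modest, with over-oxidation to the enal and some oxidation at internal allylic positions. The fallback rebuilds the oxidised terminus instead of oxidising it. It sets out from 2. NBS in aqueous THF (0 °C) gives the terminal bromohydrin F8. t-BuOK (THF, 0 °C) closes it to the terminal epoxide F9. H5IO6 (THF–H2O) cleaves this to the trisnor aldehyde F10. 2-(Triphenylphosphoranylidene)propanal (toluene, 80 °C) gives the (E)-enal F11. NaBH4/CeCl3 (MeOH, 0 °C) reduces it and comes back to the route at 3.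

**Further compounds**

F1 | step 5 | (2E,6E)-9-[(2S,3S)-3-(but-3-en-1-yl)-3-methyloxiran-2-yl]-3,7-dimethylnona-2,6-dien-1-ol | OC/C=C(\C)CC/C=C(\C)CC[C@@H]1O[C@@]1(C)CCC=C
F2 | step 5 | (2S,3S)-3-[(3E,7E)-9-bromo-3,7-dimethylnona-3,7-dien-1-yl]-2-(but-3-en-1-yl)-2-methyloxirane | BrC/C=C(\C)CC/C=C(\C)CC[C@@H]1O[C@@]1(C)CCC=C
F3 | step 5 | 3-[(phenylsulfonyl)methyl]furan | O=S(=O)(Cc1ccoc1)c1ccccc1
F4 | step 5 | 3-[(3E,7E)-10-[(2S,3S)-3-(but-3-en-1-yl)-3-methyloxiran-2-yl]-4,8-dimethyl-1-(phenylsulfonyl)deca-3,7-dien-1-yl]furan (both epimers at C-1) | C/C(=C\CC(c1ccoc1)S(=O)(=O)c1ccccc1)CC/C=C(\C)CC[C@@H]1O[C@@]1(C)CCC=C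
F5 | step 4 | tert-butyl (2E,6E)-9-[(2S,3S)-3-[3-(cyclohexylimino)propyl]-3-methyloxiran-2-yl]-3,7-dimethylnona-2,6-dien-1-yl carbonate | CC(C)(C)OC(=O)OC/C=C(\C)CC/C=C(\C)CC[C@@H]1O[C@@]1(C)CCC=NC2CCCCC2
F6 | step 4 | tert-butyl (2E,6E)-3,7-dimethyl-9-[(2S,3S)-3-methyl-3-(3-oxopropyl)oxiran-2-yl]nona-2,6-dien-1-yl carbonate | CC(C)(C)OC(=O)OC/C=C(\C)CC/C=C(\C)CC[C@@H]1O[C@@]1(C)CCC=O
F7 | step 4 | methyl (2E)-5-[(2S,3S)-3-[(3E,7E)-9-[(tert-butoxycarbonyl)oxy]-3,7-dimethylnona-3,7-dien-1-yl]-2-methyloxiran-2-yl]-2-methylpent-2-enoate | CC(C)(C)OC(=O)OC/C=C(\C)CC/C=C(\C)CC[C@@H]1O[C@@]1(C)CC/C=C(\C)C(=O)OC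
F8 | step 2 | tert-butyl (2E,6E)-10-bromo-11-hydroxy-3,7,11-trimethyldodeca-2,6-dien-1-yl carbonate (racemic) | CC(C)(C)OC(=O)OC/C=C(\C)CC/C=C(\C)CCC(Br)C(C)(C)O
F9 | step 2 | tert-butyl (2E,6E)-9-(3,3-dimethyloxiran-2-yl)-3,7-dimethylnona-2,6-dien-1-yl carbonate (racemic) | CC(C)(C)OC(=O)OC/C=C(\C)CC/C=C(\C)CCC1OC1(C)C
F10 | step 2 | tert-butyl (2E,6E)-3,7-dimethyl-10-oxodeca-2,6-dien-1-yl carbonate | CC(C)(C)OC(=O)OC/C=C(\C)CC/C=C(\C)CCC=O
F11 | step 2 | tert-butyl (2E,6E,10E)-3,7,11-trimethyl-12-oxododeca-2,6,10-trien-1-yl carbonate | CC(C)(C)OC(=O)OC/C=C(\C)CC/C=C(\C)CC/C=C(\C)C=O
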